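**Assumptions**
- The target stereochemistry is taken exactly as the SMILES gives it: ring C–OAr is R, ring C–OH is S, ring C–side chain is R, and the side-chain CH(CH3) is S. OAr and OH are cis to each other and both trans to the side chain. "Demethoxy" means the 4-hydroxyphenyl end of the curcuminoid.
- The cross-metathesis gives the (E)-enoate as the major isomer, which is separable from the Z isomer.
- (S)-DTBM-SEGPHOS is assumed to be the matched ligand enantiomer in step 4. This is confirmed by a two-run screen against the (R) ligand.

**Retrosynthetic overview**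
1. The curcuminoid is disconnected by Pabon condensation into the vanillin-type aryl ether aldehyde and 6-(4-hydroxyphenyl)hex-5-ene-2,4-dione.
2. The aryl ether and the ring OH are formed together in one step. A Pd-catalysed cis-1,4 addition of vanillin to a 1-methylcyclohexa-1,3-diene monoepoxide opens the epoxide and delivers both oxygens anti to the side chain. This is the bold key step, in place of a Mitsunobu or SNAr ether.
3. The side-chain ketone comes from a Weinreb amide. Its CH(CH3) stereocentre comes from CuH asymmetric 1,4-reduction of a β,β-disubstituted enoate, which is made by cross-metathesis of carvone's isopropenyl group.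
4. The cyclohexane ring is never built. It comes from (S)-carvone, which is converted to the cyclohexadiene through the enol triflate. The only new rings are the epoxide (formed then opened) and none others; the aryl ring comes from vanillin.

---

**Step 1**
Reactants: 1 (S)-carvone; 2 N-phenylbis(trifluoromethanesulfonimide)
Product: 3 (3S)-6-methyl-3-(prop-1-en-2-yl)cyclohexa-1,5-dien-1-yl triflate
Conditions: KHMDS, THF, –78 °C; then 2, –78 → 0 °C
Reagents that add atoms: 2, PhNTf2, O=S(=O)(N(c1ccccc1)S(=O)(=O)C(F)(F)F)C(F)(F)F
Why: Kinetic deprotonation at C6 is the only α′-site, and O-triflation gives the cross-conjugated dienyl triflate (enol triflation). The C5 stereocentre is not touched.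

**Step 2**
Reactants: 3; 4 methyl acrylate
Product: 5 methyl (2E)-3-[(1S)-4-methyl-3-(triflyloxy)cyclohexa-2,4-dien-1-yl]but-2-enoate
Conditions: 4 (5 equiv), Hoveyda–Grubbs II (5 mol %), 1,4-benzoquinone (10 mol %), CH2Cl2, 40 °C
Reagents that add atoms: 4, methyl acrylate, C=CC(=O)OC
Why: Olefin cross-metathesis (Hoveyda–Grubbs II) converts the 1,1-disubstituted isopropenyl group, the only reactive alkene, into the trisubstituted (E)-enoate while the electron-poor cyclic dienyl triflate is inert. No stereocentre is made or altered.

**Step 3**
Reactant: 5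
Product: 6 methyl (2E)-3-[(1S)-4-methylcyclohexa-2,4-dien-1-yl]but-2-enoate
Conditions: Pd(OAc)2 (5 mol %), PPh3 (10 mol %), HCO2H, n-Bu3N, DMF, 60 °C
Reagents that add atoms: none
Why: Pd-catalysed formate hydrogenolysis of the vinyl triflate (Cacchi/Scott reduction) replaces C–OTf by C–H. This gives the 2-methylcyclohexa-1,3-diene (sesquiphellandrene-type) and the enoate survives.

**Step 4**
Reactant: 6
Product: 7 methyl (3S)-3-[(1R)-4-methylcyclohexa-2,4-dien-1-yl]butanoate
Conditions: Cu(OAc)2·H2O (5 mol %), (S)-DTBM-SEGPHOS (5.5 mol %), TMDS, t-BuOH, toluene, 0 °C → rt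
Reagents that add atoms: none (only H is added)
Why: CuH asymmetric 1,4-reduction of the β,β-disubstituted enoate (Buchwald–Lipshutz) sets the side-chain CH(CH3) stereocentre, with the catalyst dominating and the ring stereocentre a minor influence. Only the conjugated enoate is reduced, and the diene is assumed to survive.

**Step 5**
Reactants: 7; 8 N,O-dimethylhydroxylamine hydrochloride
Product: 9 (3S)-N-methoxy-N-methyl-3-[(1R)-4-methylcyclohexa-2,4-dien-1-yl]butanamide
Conditions: 8, i-PrMgCl (3 equiv), THF, –20 → 0 °C
Reagents that add atoms: 8, MeNHOMe·HCl, CNOC.Cl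
Why: Grignard-mediated Weinreb amidation (Williams) converts the ester to the Weinreb amide without touching the diene or either stereocentre.

**Step 6**
Reactants: 9; 10 2-methylprop-1-en-1-ylmagnesium bromide
Product: 11 (6S)-2-methyl-6-[(1R)-4-methylcyclohexa-2,4-dien-1-yl]hept-2-en-4-one
Conditions: 10 (2.5 equiv), THF, 0 °C, then NH4Cl (aq)
Reagents that add atoms: 10, CC(C)=C[Mg]Br
Why: Nahm–Weinreb ketone synthesis stops at the chelated tetrahedral intermediate, so the dienone forms with no over-addition.

**Step 7**
Reactants: 11; 12 dimethyldioxirane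
Product: 13 (6S)-2-methyl-6-[(1R,4R,6S)-1-methyl-7-oxabicyclo[4.1.0]hept-2-en-4-yl]hept-2-en-4-one (the vinyl epoxide; epoxide O trans to the side chain)
Conditions: DMDO (0.95 equiv, acetone), CH2Cl2, –20 °C; filter through basic alumina and use at once
Reagents that add atoms: 12, DMDO, CC1(C)OO1
Why: Neutral Murray epoxidation attacks the more electron-rich trisubstituted ring alkene, not the disubstituted one or the enone. Attack anti to the pseudo-axial side chain sets both epoxide carbons (epoxide O on the face opposite the C4 side chain), with modest selectivity; the minor cis-epoxide is removed after step 8.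

**Step 8**
Reactants: 13; 14 vanillin
Product: 15 4-{[(1R,4S,6R)-4-hydroxy-3-methyl-6-[(2S)-6-methyl-4-oxohept-5-en-2-yl]cyclohex-2-en-1-yl]oxy}-3-methoxybenzaldehyde
Conditions: 14 (1.2 equiv), Pd(PPh3)4 (5 mol %), THF, 25 °C
Reagents that add atoms: 14, vanillin, COc1cc(C=O)ccc1O
Why: Trost-type Pd-catalysed 1,4-addition of a phenol to a diene monoepoxide (Tsuji–Trost type). Pd(0) ionises the tertiary allylic C–O bond anti to the epoxide oxygen to give a π-allyl, and the phenoxide attacks the less hindered Ca terminus anti to Pd. This puts ArO and the liberated OH cis to each other and both trans to the side chain, and creates the trisubstituted Cb=Cc alkene.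

**Step 9**
Reactants: 16 acetylacetone; 17 4-hydroxybenzaldehyde
Product: 18 (E)-6-(4-hydroxyphenyl)hex-5-ene-2,4-dione
Conditions: B2O3, 16 (3 equiv), EtOAc, 70 °C; then 17, B(OBu)3, n-BuNH2, 40 °C; then 1 M HCl, 60 °C
Reagents that add atoms: 16, CC(=O)CC(C)=O; 17, O=Cc1ccc(O)cc1
Why: Pabon condensation proceeds through the boron-complexed diketone, and excess 16 limits bis-condensation. The new alkene is E.

**Step 10**
Reactants: 15; 18
Product: 19 Demethoxybisabolocurcumin ether (target)
Conditions: 18, B2O3, EtOAc, 70 °C; then 15, B(OBu)3, n-BuNH2 (cat.), 60 °C; mild aqueous AcOH workup (pH ~4)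
Reagents that add atoms: none (the boron and amine reagents are not incorporated)
Why: A second Pabon condensation couples the free terminal methyl of 18 to the aldehyde of 15 to give the E-enone and the boron-chelated β-diketone (enol form after workup). All six stereocentres are already set and none is acidic under these conditions.

---

**Compound list**

| No. | Name | SMILES | Role |
|---|---|---|---|
| 1 | (S)-(+)-carvone | CC1=CC[C@@H](CC1=O)C(C)=C | starting material |
| 2 | PhNTf2 | O=S(=O)(N(c1ccccc1)S(=O)(=O)C(F)(F)F)C(F)(F)F | starting material |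
| 3 | carvone dienyl triflate | CC1=CC[C@@H](C=C1OS(=O)(=O)C(F)(F)F)C(C)=C | intermediate |
| 4 | methyl acrylate | C=CC(=O)OC | starting material |
| 5 | enoate dienyl triflate | CC1=CC[C@@H](C=C1OS(=O)(=O)C(F)(F)F)/C(C)=C/C(=O)OC | intermediate |
| 6 | diene enoate | CC1=CC[C@@H](C=C1)/C(C)=C/C(=O)OC | intermediate |
| 7 | saturated diene ester | COC(=O)C[C@H](C)[C@@H]1C=CC(C)=CC1 | intermediate |
| 8 | MeNHOMe·HCl | CNOC.Cl | starting material |
| 9 | Weinreb amide | CON(C)C(=O)C[C@H](C)[C@@H]1C=CC(C)=CC1 | intermediate |
| 10 | 2-methylprop-1-enylmagnesium bromide | CC(C)=C[Mg]Br | starting material |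
| 11 | diene dienone | CC(C)=CC(=O)C[C@H](C)[C@@H]1C=CC(C)=CC1 | intermediate |
| 12 | dimethyldioxirane | CC1(C)OO1 | starting material |
| 13 | vinyl epoxide | CC(C)=CC(=O)C[C@H](C)[C@@H]1C=C[C@@]2(C)O[C@H]2C1 | intermediate |
| 14 | vanillin | COc1cc(C=O)ccc1O | starting material |
| 15 | aryl ether aldehyde | COc1cc(C=O)ccc1O[C@H]1C=C(C)[C@@H](O)C[C@@H]1[C@@H](C)CC(=O)C=C(C)C | intermediate |
| 16 | acetylacetone | CC(=O)CC(C)=O | starting material |
| 17 | 4-hydroxybenzaldehyde | O=Cc1ccc(O)cc1 | starting material |
| 18 | (E)-6-(4-hydroxyphenyl)hex-5-ene-2,4-dione | CC(=O)CC(=O)/C=C/c1ccc(O)cc1 | intermediate |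
| 19 | Demethoxybisabolocurcumin ether | COc1cc(/C=C/C(O)=C/C(=O)/C=C/c2ccc(O)cc2)ccc1O[C@H]1C=C(C)[C@@H](O)C[C@@H]1[C@@H](C)CC(=O)C=C(C)C | target |

---

**Total step count:** 10.
**Longest linear sequence:** 9 steps (1 → 3 → 5 → 6 → 7 → 9 → 11 → 13 → 15 → 19). Step 9 is a parallel branch.

**Three steps most likely to fail**
1. **Step 8 (Pd cis-1,4 addition).** Pd must approach the face that carries the side chain, and isomerisation of the vinyl epoxide to an enone competes.
   - Fallback: drop the Pd route. Treat diene 11 with singlet oxygen (Rose Bengal, hν, O2) to give the endoperoxide, which has both O atoms anti to the side chain. Reduce with thiourea to the cis-1,4-diol, then silylate the less hindered Cd–OH. Arylate the Ca alkoxide by SNAr on 4-fluoro-3-methoxybenzaldehyde, which retains configuration, and remove the silyl group to reach 15.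
2. **Step 4 (CuH reduction).** The diene may compete for CuH, and the diastereoselectivity at the side-chain carbon is unproven.
   - Fallback: abandon catalyst control. Hydroformylate the isopropenyl diene made by steps 1 and 3 only (Rh/biphephos), add 10, and oxidise with DMP. This gives 11 as a roughly 1:1 mixture at the side-chain carbon, which is separated by preparative HPLC.
3. **Step 7 (epoxidation facial selectivity).** Substrate control from a remote (1,3-related) stereocentre may give only a modest ratio.
   - Fallback: use catalyst-controlled Shi epoxidation (fructose-derived ketone, Oxone), with the ketone enantiomer matched to the anti-face. The diastereomeric aryl ethers can also be separated after step 8.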